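39 % of the first end groups read as links at 80.0 min in the north-east run, so with nearly equal charges about 60.2 % of the second end groups stay unused by that reading. I hand over the bench with this note.

| flask | first end groups | second end groups | remark | time |
|---|---|---|---|---|
| north-east | 0.10 M | 0.098 M | run made earlier |  |
| south | 0.15 M | 0.098 M | run made earlier |  |
| Monday's | 0.10 M (fed, over 20 min) | 0.0980 M | all else is in the flask from the start; the feed brings no volume worth counting | 1.5 h |
| Thursday's | 0.10 M | 0.0980 M (fed, over 20 min) | all else is in the flask from the start; the feed brings no volume worth counting | 1.5 h |
| Saturday's | 0.10 M | 0.0980 M (in portions, 5, over 20 min) | first portion at the start, last at 20 min | 1.5 h |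
| Tuesday's | 0.10 M | 0.0980 M | everything together at the start | 1.5 h |

- north-east (time / min: links / %, first end groups / %): 5.00: 33, 12; 15.0: 39, 7; 25.0: 37, 1; 40.0: 41, 1; 50.0: 39, 0; 80.0: 39, 0; 90.0: 38, 0
- south (time / min: links / %, first end groups / %): 2.00: 22, 29; 3.00: 20, 20; 5.00: 29, 8; 8.00: 25, 3; 12.0: 29, 5; 20.0: 32, 1; 25.0: 33, 2

(each reading ± 2 percentage points)

- in percentages every species weighs as the first end groups in it: one self-condensation product counts as two
- for links the crystals are counted in
- as a solid, counted per litre of solution: crystals
- on the list of suspects stand: 2 first end groups -> self-condensation product; first end groups + by-product -> side product; first end groups + second end groups <-> links + by-product; crystals <-> links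

1. the flask that comes out highest in amount of links, in percent of the first end groups charged, or "all alike" when all lie within 1.5 percentage points (Monday's / Thursday's / Saturday's / Tuesday's / all alike)
2. links at the end, in percent of the first end groups charged, Monday's
3. links at the end, in percent of the first end groups charged, Thursday's
4. links at the end, in percent of the first end groups charged, Saturday's
5. links at the end, in percent of the first end groups charged, Tuesday's

I reckon with the fraction left. Leaving the side product aside, first end groups are shared between links and self-condensation product:

share to links = 1 / (1 + ρ [first end groups]/[second end groups])

Following the fraction f of second end groups left until the first end groups are gone, with u the charged ratio of first to second, gives: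

ln f = −ln(1 + (ρ − 1)u) / (ρ − 1)

With u near 1, the north-east reading gives ρ = 3.42, the selectivity factor: first end groups lost to self-condensation per one lost to links at equal concentrations. On the south charges it gives 30.9 % links, and that run reads 33 %.

At equal concentrations the share is 22.6 %. So do not touch Monday's feed of first end groups, with the second end groups in the flask from the start. I expect Tuesday's near 39 %, Monday's above that, and the two flasks that dose second end groups below 22.6 %.

The forecast gives 50 %, 16 %, 19 %, 39 % for Monday's, Thursday's, Saturday's, Tuesday's. It says of the first end groups in Thursday's that “it self-condenses within minutes”.

The flasks give 53.5 %, 16.2 %, 19.3 %, 39.2 %, in that order, so Monday's stands highest.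

    2 first end groups → self-condensation product (k = 3.00 M⁻¹ min⁻¹)
    first end groups + by-product → side product (k = 1.90 M⁻¹ min⁻¹)
    first end groups + second end groups ⇌ links + by-product (K = 13.0, k = 2.50 M⁻¹ min⁻¹)
    crystals ⇌ links, rate k4*(cs4 - [links]) while solid is left; crystals form when [links] > cs4 (solubility = 11.0 mM, k = 1.70 min⁻¹)

Taking away the path to self-condensation product shrinks the gap between Monday's and Thursday's from 37 percentage points to 3.2 points. In Monday's, the ratio of the mean concentrations over the feed is [first end groups]/[second end groups] = 0.182, so ρ gives a share of 61.6 %, and at the end that flask's links against links plus self-condensation product come to 66.0 %. In Thursday's, 5.01 stand at the end as self-condensation product per one as links, which by ρ is an effective [first end groups]/[second end groups] near 1.46.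

The runs are simulated from invented constants, and the scatter is random.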